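## Structural features

The target is a flavonol: a 4H-chromen-4-one in which benzenoid ring A is fused to pyranone ring C along C4a–C8a, with aryl ring B joined to C2 by one C–C bond. There is no stereocentre, so the problem is one of connectivity and of telling five oxygens apart. O3, O7 and O4' carry sulfate monoesters, while O5 (hydrogen-bonded to the C4 carbonyl) and O3' (the catechol neighbour of O4') stay free. The aryl sulfate monoesters are the fragile groups: acid cleaves them and they turn every intermediate into a water-soluble polyanion, so they must come last. Once unmasked, the flavonol and catechol are also oxidation-sensitive, and the pyranone is open to conjugate attack by hard nucleophiles. The real difficulty is to reach a late intermediate in which O3, O7 and O4' can be freed together while O3' keeps a group removable without acid, and to do this without differentiating the ring A oxygens by hand. The key step uses the fact that ring A is a resorcinol whose C5 hydroxyl is peri to C4=O with the C7 oxygen meta to it. C5 and C8 can come from a ketene, C6 and C7 from an alkynyl ether, and C4a and C8a are already the C5=C6 double bond of a 4-pyranone that carries O3 and ring B. The annulation therefore delivers O5 as a free chelated phenol and O7 as an ether in one operation.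

## Logic of the disconnections

**26 from 25.** The only bond cut is O3'–CH2 of a benzyl ether. It comes last because hydrogenolysis is neutral and reductive, conditions under which three aryl sulfates and a newly freed phenol are all safe. Keeping O3' masked through the sulfation removes any selectivity question inside ring B. The forward step must cleave the benzylic C–O bond without saturating C2=C3 and without acid.

**25 from 24.** The three O–S bonds at O3, O7 and O4' are cut together. Sulfate enters only here because sulfated intermediates cannot be chromatographed on silica or exposed to acid. 24 is a neutral tetraphenol with O3' blocked and O5 deactivated by its hydrogen bond to C4=O, so no fifth protecting group is needed. The forward step must complete sulfation at the weakly chelated O3 yet stop before O5.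

**24 from 23.** Three O–CH2Ar bonds of 4-methoxybenzyl ethers (O3, O7, O4') are cut in one acid step that leaves the plain benzyl ether at O3' intact. One acid-labile group at all three positions means one alkylating agent, one deprotection, and no chloromethyl ether reagent anywhere. The demand is an efficient cation scavenger, because ring A of 24 is a nucleophilic resorcinol.

**23 from 11 and 18 (key disconnection).** Ring A is opened at C5–C6, C7–C8 and C4a–C5, and a retro-Wolff shift returns C8a from C8 to the acyl carbon C5. The cut is made here because the oxygen pattern of ring A (free hydroxyl at C5, ether at C7, hydrogen at C6 and C8) is what a ketene and an alkoxyalkyne deliver, and ring C, O3 and ring B are untouched. The bicyclic flavone shrinks to a monocyclic pyranone plus a two-carbon alkyne, and O5 and O7 emerge differentiated. The forward step must generate the ketene at or below room temperature, since 18 is thermally labile, with light the arylpyranone does not absorb. The pyranone carbon that becomes C4a must bear hydrogen.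

**11 from 9.** The bond between the acyl carbon and the diazo carbon is cut, revealing a carboxylic acid and a one-carbon diazo nucleophile. Activation must avoid strong acid (three acid-labile ethers) and gaseous diazomethane; the mixed anhydride 10 and a silylated diazomethane meet both demands.

**9 from 3 and 7.** The C2–C1' bond between pyranone and ring B is cut by cross-coupling, and the ester O–CH2Ar bond of 8 is cleaved in the same flask. The bromine of 3 sits at the β-position of a vinylogous ester, which favours oxidative addition, and ring B arrives with its two oxygens already distinguished. Coupling must outrun attack of aqueous base on the pyranone.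

**3 from 2 from 1.** Two O–CH2Ar bonds (ether and ester) and then the C–Br bond are removed. Bromination precedes alkylation because only the free enolic hydroxyl activates the neighbouring ring carbon. 1 already holds ring C with O3, C4=O and the carboxyl carbon that becomes C5.

**7 from 6 from 5 from 4.** The C–B bond, the O–CH2Ar bond at the future O4' and the C–Br bond are cut in turn. Bromination para to the free hydroxyl of 4 decides that this oxygen becomes O4' (later sulfated) and the benzylated one O3' (later free).

**18 from 15 from 12 and 13.** The triple bond goes back to a 1,2-dichlorovinyl ether, which loses its chlorines by elimination and chlorine–lithium exchange via 16 and 17. The O–C bond of 15 goes back to addition of the alkoxide of 12 to 14, which forms in the flask from 13. Both forward steps must run cold and 18 must be used at once.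

## Other disconnections considered

**Alternative 1:** The cut is C2–C3 of ring C.
- **Forward step:** the aryl glyoxal A1, which carries the ring B benzyl unit as an ether on the future O1, is irradiated. The excited 1,2-dicarbonyl abstracts hydrogen from the O1–CH2 carbon, and the 1,6-biradical closes to the 3-hydroxychroman-4-one A2.
- **In favour:** the hydrogen is doubly activated (benzylic and α to oxygen). O3 is formed at the right carbon, and the stereoisomer mixture is irrelevant because C2 and C3 both become sp2. No diazo compound and no ynol ether is needed, so on reagent hazard it is better than the chosen plan.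
- **Against:** the ketone carbonyl at C4 can abstract the same hydrogen through a smaller transition state and close a five-membered benzofuranol instead. The methoxymethyl and the O3' benzyl CH2 groups offer further abstraction sites. A2 is one oxidation level too low and needs a separate dehydrogenation. A1 requires three different groups on a symmetric 1,3,5-trioxygenated ring plus a C-acylation, which costs steps.
- **Comparison:** both plans are photochemical and both need a finishing operation (heating there is replaced by oxidation here), so they are equal on that point. The chosen plan fixes regiochemistry by the polarity of 19 and 18, whereas this one depends on competition between two carbonyl groups. The step count would be similar or somewhat higher.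

**Alternative 2:** The cuts are O1–C8a, C4–C4a and O1–C2.
- **Forward step:** CsF releases the aryne from the silylaryl triflate A3. The carboxylate of the arylpropiolic acid A4 adds at C8a, the aryl anion at C4a attacks the carboxyl carbon, and the phenoxide closes onto the ynone to give the flavone A5.
- **In favour:** three bonds and ring C form in one flask from two fragments of similar size. The alkoxy group next to the aryne steers the nucleophile to the remote carbon, which is the required orientation. There is no photochemistry and no diazo compound. On convergence and scalability it is better than the chosen plan.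
- **Against:** A5 has no oxygen at C3, so a later C3 hydroxylation (metalation/boration/oxidation or epoxidation) is needed on a substrate full of acetal and benzyl ethers. Simple O-arylation of the acid by the aryne competes with acyl transfer, and 5-exo closure to an aurone competes with 6-endo closure. A3 needs a regiocontrolled ortho-silylation on an electron-rich ring.
- **Comparison:** regiocontrol by polarity is equal in both plans. The chosen plan carries O3 in from 1, while this one must add it late; the overall step count is comparable. O5 and O7 are not differentiated in A5, but that is no real loss because chelation protects O5 at the sulfation stage in either plan.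

**Alternative 3:** The cut is C4–C4a.
- **Forward step:** the aryloxyacrylic acid A6 is activated with trifluoroacetic anhydride and acylates its symmetric 3,5-dialkoxyphenoxy ring at either equivalent ortho carbon, closing ring C to the chromenone A7.
- **In favour:** symmetry removes any regiochemical question in ring A, which is equal to or better than the chosen plan. The chemistry is thermal, scalable and free of diazo reagents, and O3 is present from the start. Allyl ethers come off with a zerovalent palladium catalyst without generating benzylic cations, which is better than acid cleavage of 23 with regard to C-alkylation.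
- **Against:** the difficulty moves into A6, a tetrasubstituted alkene bearing three heteroatom substituents, which must be made with the aryloxy group cis to the carboxyl. The electron-rich rings can be trifluoroacetylated intermolecularly, and four allyl aryl ethers invite Claisen rearrangement on heating.
- **Comparison:** the key step itself is mechanistically simpler and more robust than a four-stage pericyclic cascade. The route to its precursor is longer and less certain than the route to 11, so overall step economy would be similar at best.

Key step: step 10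

Assumption: sulfate monoesters are drawn and named as free O–SO3H acids so that 26 matches the target as written. In the flask 25 and 26 would be triethylammonium salts, and the acid form is released only by a final cold cation exchange.

## Route

Step 1
Reactants: 1 comenic acid (5-hydroxy-4-oxo-4H-pyran-2-carboxylic acid)
Product: 2 6-bromo-5-hydroxy-4-oxo-4H-pyran-2-carboxylic acid
Conditions: NBS, DMF, 0 °C to rt
Reagents that add atoms: N-bromosuccinimide, O=C1CCC(=O)N1Br
Why: Electrophilic bromination of an enolic 3-hydroxy-4-pyranone; the free hydroxyl activates the one open ortho carbon (C6), which is why bromination precedes O-alkylation.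

Step 2
Reactants: 2 6-bromo-5-hydroxy-4-oxo-4H-pyran-2-carboxylic acid
Product: 3 4-methoxybenzyl 6-bromo-5-[(4-methoxybenzyl)oxy]-4-oxo-4H-pyran-2-carboxylate
Conditions: 4-methoxybenzyl chloride (2.3 equiv), K2CO3, DMF, 40 °C
Reagents that add atoms: 4-methoxybenzyl chloride, COc1ccc(CCl)cc1
Why: Twofold SN2 O-alkylation (Williamson etherification of the enol oxygen and esterification of the carboxylate) protects both acidic sites in one operation and avoids chloromethyl methyl ether.

Step 3
Reactants: 4 2-(benzyloxy)phenol
Product: 5 2-(benzyloxy)-4-bromophenol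
Conditions: NBS, MeCN, 0 °C
Reagents that add atoms: N-bromosuccinimide, O=C1CCC(=O)N1Br
Why: Electrophilic aromatic bromination goes para to the free hydroxyl, the stronger donor, so the brominated carbon becomes C1', the free oxygen O4' and the benzylated oxygen O3'.

Step 4
Reactants: 5 2-(benzyloxy)-4-bromophenol
Product: 6 2-(benzyloxy)-4-bromo-1-[(4-methoxybenzyl)oxy]benzene
Conditions: 4-methoxybenzyl chloride, K2CO3, DMF, rt
Reagents that add atoms: 4-methoxybenzyl chloride, COc1ccc(CCl)cc1
Why: Williamson etherification of the phenoxide; the resulting ether is acid-labile and orthogonal to the hydrogenolysis-only benzyl ether at the neighbouring oxygen.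

Step 5
Reactants: 6 2-(benzyloxy)-4-bromo-1-[(4-methoxybenzyl)oxy]benzene
Product: 7 2-{3-(benzyloxy)-4-[(4-methoxybenzyl)oxy]phenyl}-4,4,5,5-tetramethyl-1,3,2-dioxaborolane
Conditions: bis(pinacolato)diboron, Pd(dppf)Cl2 (3 mol %), KOAc, 1,4-dioxane, 85 °C
Reagents that add atoms: bis(pinacolato)diboron, CC1(C)OB(OC1(C)C)B1OC(C)(C)C(C)(C)O1
Why: Miyaura borylation of an electron-rich aryl bromide; acetate is too weak a base to trigger homocoupling and both ether types are inert.

Step 6
Reactants: 3 4-methoxybenzyl 6-bromo-5-[(4-methoxybenzyl)oxy]-4-oxo-4H-pyran-2-carboxylate, 7 2-{3-(benzyloxy)-4-[(4-methoxybenzyl)oxy]phenyl}-4,4,5,5-tetramethyl-1,3,2-dioxaborolane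
Product: 9 6-{3-(benzyloxy)-4-[(4-methoxybenzyl)oxy]phenyl}-5-[(4-methoxybenzyl)oxy]-4-oxo-4H-pyran-2-carboxylic acid, via biaryl PMB ester 8 (not isolated)
Conditions: Pd(dppf)Cl2 (3 mol %), K2CO3, 1,4-dioxane/H2O, 70 °C; then LiOH, THF/H2O, 0 °C to rt; 1 M HCl to pH 3, 0 °C
Reagents that add atoms: lithium hydroxide, [Li+].[OH-]
Why: Suzuki–Miyaura coupling: zerovalent palladium formed from Pd(dppf)Cl2 inserts readily into the C–Br bond of the vinylogous acyl bromide and couples it with the boronate. Hydroxide then cleaves the ester of 8 at the acyl carbon in the same flask, so the ester never needs isolating.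

Step 7
Reactants: 9 6-{3-(benzyloxy)-4-[(4-methoxybenzyl)oxy]phenyl}-5-[(4-methoxybenzyl)oxy]-4-oxo-4H-pyran-2-carboxylic acid
Product: 11 2-{3-(benzyloxy)-4-[(4-methoxybenzyl)oxy]phenyl}-6-(2-diazoacetyl)-3-[(4-methoxybenzyl)oxy]-4H-pyran-4-one, via mixed carbonic anhydride 10 (not isolated)
Conditions: ClCO2Et, Et3N, THF, −15 °C; then Me3SiCHN2 (2 M in hexanes, 2 equiv), MeCN, 0 °C to rt; excess reagent quenched with dilute AcOH at 0 °C
Reagents that add atoms: (trimethylsilyl)diazomethane, C[Si](C)(C)C=[N+]=[N-]
Why: C-acylation of the diazo carbon by the mixed anhydride followed by loss of the silyl group (the diazoketone stage of an Arndt–Eistert sequence). Activation is non-acidic, so the three benzylic ethers survive, and no diazomethane gas is generated; the reagent is still toxic by inhalation and is handled in a hood.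

Step 8
Reactants: 12 4-methoxybenzyl alcohol, 13 trichloroethylene
Product: 15 (E)-1,2-dichlorovinyl 4-methoxybenzyl ether, via dichloroethyne 14 (not isolated)
Conditions: KH, THF, 0 °C; then Cl2C=CHCl, −50 °C to rt, under N2, dilute
Reagents that add atoms: none
Why: The potassium alkoxide dehydrochlorinates trichloroethylene to dichloroethyne and adds to it in anti fashion; protonation gives the E-dichlorovinyl ether (the established alkoxide/trichloroethylene route). The hazardous alkyne exists only in dilute solution and is never concentrated.

Step 9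
Reactants: 15 (E)-1,2-dichlorovinyl 4-methoxybenzyl ether
Product: 18 ethynyl 4-methoxybenzyl ether, via chloroethynyl ether 16 (not isolated), via lithium alkoxyacetylide 17 (not isolated)
Conditions: n-BuLi (2.2 equiv), THF, −78 to −40 °C; MeOH, −78 °C; cold aqueous work-up, used at once as a solution kept below 0 °C
Reagents that add atoms: none
Why: Deprotonation of the vinylic C–H with loss of chloride gives the chloroalkyne, chlorine–lithium exchange gives the acetylide, and cold protonation gives the terminal ynol ether. The vinylic hydrogen is far more acidic than the benzylic ones at −78 °C.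

Step 10
Reactants: 11 2-{3-(benzyloxy)-4-[(4-methoxybenzyl)oxy]phenyl}-6-(2-diazoacetyl)-3-[(4-methoxybenzyl)oxy]-4H-pyran-4-one, 18 ethynyl 4-methoxybenzyl ether
Product: 23 2-{3-(benzyloxy)-4-[(4-methoxybenzyl)oxy]phenyl}-5-hydroxy-3,7-bis[(4-methoxybenzyl)oxy]-4H-chromen-4-one, via pyranylketene 19 (not isolated), via alkoxycyclobutenone 20 (not isolated), via dienylketene 21 (not isolated), via 4aH-chromene-4,5-dione 22 (not isolated)
Conditions: 18 (2 equiv), hν (LED, 420–450 nm), ClCH2CH2Cl, 15–20 °C; then 80 °C
Reagents that add atoms: none
Why: Excitation of the diazoketone band of 11 expels N2 and shifts the pyranyl carbon (future C8a) from the acyl carbon to the diazo carbon (photochemical Wolff rearrangement), giving ketene 19 whose carbonyl carbon is the future C5 and whose α-carbon is the future C8. The electron-rich alkyne 18 adds across the ketene C=C in a polarity-controlled (2+2) cycloaddition, its nucleophilic CH terminus bonding to the ketene carbonyl carbon (C5–C6) and its oxygenated carbon to the α-carbon (C7–C8), which gives the four-membered 3-alkoxycyclobutenone 20. Warming opens 20 by reversible 4π electrocyclic cleavage of C5–C8 to dienylketene 21, and the isomer with C6 and C8a cis closes ring A by a thermal disrotatory 6π electrocyclisation between the ketene carbon and C4a, the only carbon neighbour of C8a (the other neighbour is O1). Dienone 22 then tautomerises to phenol 23, driven by aromatisation and by the hydrogen bond from O5–H to the C4 carbonyl. The closest known reaction type is the Danheiser benzannulation in its diazoketone variant with alkoxyacetylenes, in which vinyl and heteroaryl diazoketones serve as the ketene source. No stereocentre persists, since the sp3 centres of 20 and 22 are transient and racemic. The step needs regiocontrol in the cycloaddition, which the matched polarity of ketene and ynol ether supplies, and selective excitation of the diazo chromophore, for which light above 400 nm is chosen so that the arylpyranone and the product are barely excited; the mixture is kept at or below 20 °C until 11 is consumed because benzylic alkynyl ethers rearrange on heating.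

Step 11
Reactants: 23 2-{3-(benzyloxy)-4-[(4-methoxybenzyl)oxy]phenyl}-5-hydroxy-3,7-bis[(4-methoxybenzyl)oxy]-4H-chromen-4-one
Product: 24 2-[3-(benzyloxy)-4-hydroxyphenyl]-3,5,7-trihydroxy-4H-chromen-4-one
Conditions: CF3CO2H, anisole (20 equiv), CH2Cl2, 0 °C
Reagents that add atoms: none
Why: Acidolysis of the three 4-methoxybenzyl ethers through the stabilised benzylic cation, which excess anisole traps by Friedel–Crafts alkylation before it can attack ring A. The unsubstituted benzyl ether does not ionise under these conditions.

Step 12
Reactants: 24 2-[3-(benzyloxy)-4-hydroxyphenyl]-3,5,7-trihydroxy-4H-chromen-4-one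
Product: 25 2-[3-(benzyloxy)-4-(sulfooxy)phenyl]-5-hydroxy-3,7-bis(sulfooxy)-4H-chromen-4-one (handled as the tris(triethylammonium) salt)
Conditions: SO3·NMe3 (6 equiv), Et3N, DMF, 40 °C; reverse-phase chromatography
Reagents that add atoms: sulfur trioxide–trimethylamine complex, C[N+](C)(C)S(=O)(=O)[O-]
Why: O-sulfonation of the phenoxides by transfer of SO3 from the amine complex. O7 and O4' are the most acidic and react first, O3 follows, and O5 is held back by its strong six-membered hydrogen bond to C4=O, so a limited excess should stop at the trisulfate.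

Step 13
Reactants: 25 2-[3-(benzyloxy)-4-(sulfooxy)phenyl]-5-hydroxy-3,7-bis(sulfooxy)-4H-chromen-4-one
Product: 26 2-[3-hydroxy-4-(sulfooxy)phenyl]-5-hydroxy-3,7-bis(sulfooxy)-4H-chromen-4-one (quercetin 3,4',7-trisulfate)
Conditions: H2 (1 atm), Pd/C, MeOH/H2O (pH about 7), rt; then sulfonic acid cation-exchange resin (H+ form), 0 °C, freeze-drying
Reagents that add atoms: none
Why: Hydrogenolysis of the benzyl aryl ether on palladium at neutral pH; aryl sulfate salts are inert to these conditions and the conjugated, chelated C2=C3 bond of a flavonol is not reduced at atmospheric pressure.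

## Compound list

1 | comenic acid (5-hydroxy-4-oxo-4H-pyran-2-carboxylic acid) | O=C(O)c1cc(=O)c(O)co1 | starting material
2 | 6-bromo-5-hydroxy-4-oxo-4H-pyran-2-carboxylic acid | O=C(O)c1cc(=O)c(O)c(Br)o1 | intermediate
3 | 4-methoxybenzyl 6-bromo-5-[(4-methoxybenzyl)oxy]-4-oxo-4H-pyran-2-carboxylate | COc1ccc(COC(=O)c2cc(=O)c(OCc3ccc(OC)cc3)c(Br)o2)cc1 | intermediate
4 | 2-(benzyloxy)phenol | Oc1ccccc1OCc1ccccc1 | starting material
5 | 2-(benzyloxy)-4-bromophenol | Oc1ccc(Br)cc1OCc1ccccc1 | intermediate
6 | 2-(benzyloxy)-4-bromo-1-[(4-methoxybenzyl)oxy]benzene | COc1ccc(COc2ccc(Br)cc2OCc2ccccc2)cc1 | intermediate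
7 | 2-{3-(benzyloxy)-4-[(4-methoxybenzyl)oxy]phenyl}-4,4,5,5-tetramethyl-1,3,2-dioxaborolane | COc1ccc(COc2ccc(B3OC(C)(C)C(C)(C)O3)cc2OCc2ccccc2)cc1 | intermediate
8 | 4-methoxybenzyl 6-{3-(benzyloxy)-4-[(4-methoxybenzyl)oxy]phenyl}-5-[(4-methoxybenzyl)oxy]-4-oxo-4H-pyran-2-carboxylate | COc1ccc(COC(=O)c2cc(=O)c(OCc3ccc(OC)cc3)c(-c3ccc(OCc4ccc(OC)cc4)c(OCc4ccccc4)c3)o2)cc1 | intermediate (not isolated)
9 | 6-{3-(benzyloxy)-4-[(4-methoxybenzyl)oxy]phenyl}-5-[(4-methoxybenzyl)oxy]-4-oxo-4H-pyran-2-carboxylic acid | O=C(O)c1cc(=O)c(OCc2ccc(OC)cc2)c(-c2ccc(OCc3ccc(OC)cc3)c(OCc3ccccc3)c2)o1 | intermediate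
10 | ethyl carbonic anhydride of 9 | CCOC(=O)OC(=O)c1cc(=O)c(OCc2ccc(OC)cc2)c(-c2ccc(OCc3ccc(OC)cc3)c(OCc3ccccc3)c2)o1 | intermediate (not isolated)
11 | 2-{3-(benzyloxy)-4-[(4-methoxybenzyl)oxy]phenyl}-6-(2-diazoacetyl)-3-[(4-methoxybenzyl)oxy]-4H-pyran-4-one | O=c1cc(C(=O)C=[N+]=[N-])oc(-c2ccc(OCc3ccc(OC)cc3)c(OCc3ccccc3)c2)c1OCc1ccc(OC)cc1 | intermediate
12 | 4-methoxybenzyl alcohol | COc1ccc(CO)cc1 | starting material
13 | trichloroethylene | ClC=C(Cl)Cl | starting material
14 | dichloroethyne | ClC#CCl | intermediate (not isolated)
15 | (E)-1,2-dichlorovinyl 4-methoxybenzyl ether | COc1ccc(CO/C(Cl)=C\Cl)cc1 | intermediate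
16 | chloroethynyl 4-methoxybenzyl ether | COc1ccc(COC#CCl)cc1 | intermediate (not isolated)
17 | lithium 2-[(4-methoxybenzyl)oxy]ethynide | [Li]C#COCc1ccc(OC)cc1 | intermediate (not isolated)
18 | ethynyl 4-methoxybenzyl ether | C#COCc1ccc(OC)cc1 | intermediate
19 | {6-{3-(benzyloxy)-4-[(4-methoxybenzyl)oxy]phenyl}-5-[(4-methoxybenzyl)oxy]-4-oxo-4H-pyran-2-yl}ketene | O=C=Cc1cc(=O)c(OCc2ccc(OC)cc2)c(-c2ccc(OCc3ccc(OC)cc3)c(OCc3ccccc3)c2)o1 | intermediate (not isolated)
20 | 2-{3-(benzyloxy)-4-[(4-methoxybenzyl)oxy]phenyl}-3-[(4-methoxybenzyl)oxy]-6-{2-[(4-methoxybenzyl)oxy]-4-oxocyclobut-2-en-1-yl}-4H-pyran-4-one (racemic) | O=C1C=C(OCc2ccc(OC)cc2)C1c1cc(=O)c(OCc2ccc(OC)cc2)c(-c2ccc(OCc3ccc(OC)cc3)c(OCc3ccccc3)c2)o1 | intermediate (not isolated)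
21 | (3E)-4-{6-{3-(benzyloxy)-4-[(4-methoxybenzyl)oxy]phenyl}-5-[(4-methoxybenzyl)oxy]-4-oxo-4H-pyran-2-yl}-3-[(4-methoxybenzyl)oxy]buta-1,3-dien-1-one | O=C=C/C(OCc1ccc(OC)cc1)=C\c1cc(=O)c(OCc2ccc(OC)cc2)c(-c2ccc(OCc3ccc(OC)cc3)c(OCc3ccccc3)c2)o1 | intermediate (not isolated)
22 | 2-{3-(benzyloxy)-4-[(4-methoxybenzyl)oxy]phenyl}-3,7-bis[(4-methoxybenzyl)oxy]-4aH-chromene-4,5-dione (racemic) | O=C1C=C(OCc2ccc(OC)cc2)C=C2OC(c3ccc(OCc4ccc(OC)cc4)c(OCc4ccccc4)c3)=C(OCc3ccc(OC)cc3)C(=O)C12 | intermediate (not isolated)
23 | 2-{3-(benzyloxy)-4-[(4-methoxybenzyl)oxy]phenyl}-5-hydroxy-3,7-bis[(4-methoxybenzyl)oxy]-4H-chromen-4-one | O=c1c(OCc2ccc(OC)cc2)c(-c2ccc(OCc3ccc(OC)cc3)c(OCc3ccccc3)c2)oc2cc(OCc3ccc(OC)cc3)cc(O)c12 | intermediate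
24 | 2-[3-(benzyloxy)-4-hydroxyphenyl]-3,5,7-trihydroxy-4H-chromen-4-one | O=c1c(O)c(-c2ccc(O)c(OCc3ccccc3)c2)oc2cc(O)cc(O)c12 | intermediate
25 | 2-[3-(benzyloxy)-4-(sulfooxy)phenyl]-5-hydroxy-3,7-bis(sulfooxy)-4H-chromen-4-one | O=c1c(OS(=O)(=O)O)c(-c2ccc(OS(=O)(=O)O)c(OCc3ccccc3)c2)oc2cc(OS(=O)(=O)O)cc(O)c12 | intermediate
26 | 2-[3-hydroxy-4-(sulfooxy)phenyl]-5-hydroxy-3,7-bis(sulfooxy)-4H-chromen-4-one (quercetin 3,4',7-trisulfate) | O=c1c(OS(=O)(=O)O)c(-c2ccc(OS(=O)(=O)O)c(O)c2)oc2cc(OS(=O)(=O)O)cc(O)c12 | target

## Step count and least certain steps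

Total step count: 13. Longest linear sequence: 9 steps (steps 3, 4, 5, 6, 7, 10, 11, 12 and 13, starting from 4).

**Step 10 (key step).**
- *What may go wrong:* the Wolff rearrangement may be slow if the diazo band is weak at the chosen wavelength, so that light is absorbed unproductively. Thermal sigmatropic rearrangement of 18 may compete with the cycloaddition. Ketene 19 may be intercepted by moisture or dimerise. The cascade may stall at cyclobutenone 20 if ring opening needs more heat than the ethers tolerate.
- *Fallback (sets out from 11, comes back at 23):* the ketene is generated in the dark. Thermal Wolff rearrangement of 11 with AgO2CPh and Et3N in aqueous THF should give the pyranylacetic acid F1. 1-Chloro-N,N,2-trimethylprop-1-en-1-amine in CH2Cl2 at 0 °C converts it under neutral conditions into the pyranylacetyl chloride F2. Slow addition of i-Pr2NEt to F2 and 18 at 20 °C releases 19 by dehydrochlorination, which passes through 20, 21 and 22 and reaches 23 after warming.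

**Step 9.**
- *What may go wrong:* benzylic metalation followed by anionic rearrangement during the butyllithium stage, and sigmatropic rearrangement or hydration of 18 during work-up and concentration.
- *Fallback (sets out from 13 and 11, comes back at 24):* a tert-butyl ynol ether, which has no benzylic C–H and cannot undergo the benzyl-type shift. tert-Butanol and 13 under the conditions of step 8 should give (E)-1,2-dichlorovinyl tert-butyl ether F3. n-BuLi and then methanol convert it into tert-butoxyethyne F4, a volatile liquid that can be distilled cold. F4 and 11 under the conditions of step 10, with excess F4 removed under vacuum before warming, should give the 7-tert-butoxy flavone F5. The acid conditions of step 11 then remove the tert-butyl group together with the two 4-methoxybenzyl groups to reach 24.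

**Step 7.**
- *What may go wrong:* incomplete C-acylation of the weakly nucleophilic silyldiazomethane, and dipolar cycloaddition or conjugate addition of the diazo reagent to the electron-poor double bond of the pyranone next to the activated carboxyl.
- *Fallback (sets out from 9, comes back at 11):* deacylative diazo transfer, which needs no diazoalkane. 9 is coupled with N,O-dimethylhydroxylamine hydrochloride (EDC·HCl, i-Pr2NEt) to the N-methoxy-N-methylamide F6. MeMgBr at −40 °C gives the methyl ketone F7. Its lithium enolate (LiN(SiMe3)2, −78 °C) is acylated with 2,2,2-trifluoroethyl trifluoroacetate to the trifluoromethyl 1,3-diketone F8. F8 reacts with 4-acetamidobenzenesulfonyl azide, Et3N and water in MeCN, with loss of the trifluoroacetyl group, to give 11.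

**Step 12.**
- *What may go wrong:* incomplete sulfation at the weakly chelated O3 next to ring B, over-sulfation at O5 under forcing conditions, and poor separation of polyanions that differ by one sulfate.
- *Fallback (sets out from 24, comes back at 25):* sulfate is introduced as neutral diesters. 24 with 2,2,2-trichloroethyl chlorosulfate (3.3 equiv), Et3N and DMAP in THF should give the tris(trichloroethyl sulfate) F9, which can be purified on silica before any polyanion exists. Zn dust and ammonium formate in methanol then unmask the three sulfate monoesters by reductive fragmentation to give 25.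

**Step 6.**
- *What may go wrong:* displacement of the activated bromide or opening of the pyranone by hydroxide or carbonate before oxidative addition, protodeboronation of the electron-rich boronate, and ring opening during saponification.
- *Fallback (sets out from 6 and 3, comes back at 9):* an anhydrous Negishi coupling that exposes the bromopyranone to no hydroxide. Bromine–lithium exchange on 6 (n-BuLi, THF, −78 °C) and transmetalation with ZnCl2 give the arylzinc chloride F10. Coupling with 3 (Pd(PPh3)4, THF, 40 °C) gives 8, now isolated, and a separate saponification with LiOH at 0 °C gives 9.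

## Further compounds

F1 | step 10 | {6-{3-(benzyloxy)-4-[(4-methoxybenzyl)oxy]phenyl}-5-[(4-methoxybenzyl)oxy]-4-oxo-4H-pyran-2-yl}acetic acid | OC(=O)Cc1cc(=O)c(OCc2ccc(OC)cc2)c(-c2ccc(OCc3ccc(OC)cc3)c(OCc3ccccc3)c2)o1
F2 | step 10 | {6-{3-(benzyloxy)-4-[(4-methoxybenzyl)oxy]phenyl}-5-[(4-methoxybenzyl)oxy]-4-oxo-4H-pyran-2-yl}acetyl chloride | ClC(=O)Cc1cc(=O)c(OCc2ccc(OC)cc2)c(-c2ccc(OCc3ccc(OC)cc3)c(OCc3ccccc3)c2)o1
F3 | step 9 | (E)-1,2-dichlorovinyl tert-butyl ether | CC(C)(C)O/C(Cl)=C\Cl
F4 | step 9 | tert-butoxyethyne | C#COC(C)(C)C
F5 | step 9 | 2-{3-(benzyloxy)-4-[(4-methoxybenzyl)oxy]phenyl}-7-tert-butoxy-5-hydroxy-3-[(4-methoxybenzyl)oxy]-4H-chromen-4-one | O=c1c(OCc2ccc(OC)cc2)c(-c2ccc(OCc3ccc(OC)cc3)c(OCc3ccccc3)c2)oc2cc(OC(C)(C)C)cc(O)c12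
F6 | step 7 | 6-{3-(benzyloxy)-4-[(4-methoxybenzyl)oxy]phenyl}-N-methoxy-5-[(4-methoxybenzyl)oxy]-N-methyl-4-oxo-4H-pyran-2-carboxamide | CON(C)C(=O)c1cc(=O)c(OCc2ccc(OC)cc2)c(-c2ccc(OCc3ccc(OC)cc3)c(OCc3ccccc3)c2)o1
F7 | step 7 | 6-acetyl-2-{3-(benzyloxy)-4-[(4-methoxybenzyl)oxy]phenyl}-3-[(4-methoxybenzyl)oxy]-4H-pyran-4-one | CC(=O)c1cc(=O)c(OCc2ccc(OC)cc2)c(-c2ccc(OCc3ccc(OC)cc3)c(OCc3ccccc3)c2)o1
F8 | step 7 | 1-{6-{3-(benzyloxy)-4-[(4-methoxybenzyl)oxy]phenyl}-5-[(4-methoxybenzyl)oxy]-4-oxo-4H-pyran-2-yl}-4,4,4-trifluorobutane-1,3-dione | O=C(CC(=O)C(F)(F)F)c1cc(=O)c(OCc2ccc(OC)cc2)c(-c2ccc(OCc3ccc(OC)cc3)c(OCc3ccccc3)c2)o1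
F9 | step 12 | 2-[3-(benzyloxy)-4-{[(2,2,2-trichloroethoxy)sulfonyl]oxy}phenyl]-5-hydroxy-3,7-bis{[(2,2,2-trichloroethoxy)sulfonyl]oxy}-4H-chromen-4-one | O=c1c(OS(=O)(=O)OCC(Cl)(Cl)Cl)c(-c2ccc(OS(=O)(=O)OCC(Cl)(Cl)Cl)c(OCc3ccccc3)c2)oc2cc(OS(=O)(=O)OCC(Cl)(Cl)Cl)cc(O)c12
F10 | step 6 | {3-(benzyloxy)-4-[(4-methoxybenzyl)oxy]phenyl}zinc chloride | Cl[Zn]c1ccc(OCc2ccc(OC)cc2)c(OCc2ccccc2)c1
A1 | alternative 1 | 3-{[3-(benzyloxy)-4-(methoxymethoxy)benzyl]oxy}-5-(methoxymethoxy)-2-(2-oxoacetyl)phenyl 2,2-dimethylpropanoate | O=CC(=O)c1c(OCc2ccc(OCOC)c(OCc3ccccc3)c2)cc(OCOC)cc1OC(=O)C(C)(C)C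
A2 | alternative 1 | 2-[3-(benzyloxy)-4-(methoxymethoxy)phenyl]-3-hydroxy-7-(methoxymethoxy)-5-(pivaloyloxy)chroman-4-one (mixture of stereoisomers) | O=C1C(O)C(c2ccc(OCOC)c(OCc3ccccc3)c2)Oc2cc(OCOC)cc(OC(=O)C(C)(C)C)c21
A3 | alternative 2 | 3,5-bis(methoxymethoxy)-2-(trimethylsilyl)phenyl trifluoromethanesulfonate | COCOc1cc(OCOC)c([Si](C)(C)C)c(OS(=O)(=O)C(F)(F)F)c1
A4 | alternative 2 | 3-[3-(benzyloxy)-4-(methoxymethoxy)phenyl]prop-2-ynoic acid | O=C(O)C#Cc1ccc(OCOC)c(OCc2ccccc2)c1
A5 | alternative 2 | 2-[3-(benzyloxy)-4-(methoxymethoxy)phenyl]-5,7-bis(methoxymethoxy)-4H-chromen-4-one | O=c1cc(-c2ccc(OCOC)c(OCc3ccccc3)c2)oc2cc(OCOC)cc(OCOC)c12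
A6 | alternative 3 | (2E)-2-(allyloxy)-3-[4-(allyloxy)-3-(benzyloxy)phenyl]-3-[3,5-bis(allyloxy)phenoxy]prop-2-enoic acid | OC(=O)/C(OCC=C)=C(\Oc1cc(OCC=C)cc(OCC=C)c1)c1ccc(OCC=C)c(OCc2ccccc2)c1
A7 | alternative 3 | 3,5,7-tris(allyloxy)-2-[4-(allyloxy)-3-(benzyloxy)phenyl]-4H-chromen-4-one | O=c1c(OCC=C)c(-c2ccc(OCC=C)c(OCc3ccccc3)c2)oc2cc(OCC=C)cc(OCC=C)c12
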